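**Retrosynthetic overview**
1. Target 12 ⇐ 11 by hydrogenolysis of the two B-ring benzyl ethers; 11 ⇐ flavone 9 by installing the C3–O bond (epoxidation and ring opening of C2=C3).
2. Key disconnection: the O1–C8a bond of 9 ⇐ open-chain β-diketone 6, closed by a dehydrogenative C(aryl)–H/O–H coupling through a p-quinone monoketal; the phenol already present in 6 ends up as the 5-OH.
3. 6 ⇐ crossed Claisen condensation of acetophenone 4 with benzoate 5; 4 ⇐ Fries acylation of phenol 1.
4. Ring order: rings A and B are bought intact (in 1 and 5); the pyranone ring C is the only ring formed (step 3).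

Assumption: the target has no stereocentre, so no enantiocontrol is needed (the transient stereocentres in 8 and 10 are racemic and destroyed in the same flask); 1 and 5 are taken as catalogue materials.

**Step 1**
Reactants: 1 2,3,4-trimethoxyphenol; 2 acetic acid
Product: 4 1-(2-hydroxy-3,4,5-trimethoxyphenyl)ethanone, via aryl acetate 3 (not isolated)
Conditions: AcOH, BF3·OEt2 (3 equiv), 90 °C, 2 h; then H2O
Reagents that add atoms: none
Why: Fries rearrangement (Friedel–Crafts acylation): BF3 acetylates the phenol and moves the acetyl to C6, the only open position ortho to OH (para is blocked by OMe) and para to the 3-OMe, and the o-hydroxy ketone is held as a chelate so the methyl ethers are untouched.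

**Step 2**
Reactants: 4 1-(2-hydroxy-3,4,5-trimethoxyphenyl)ethanone; 5 methyl 3,4-bis(benzyloxy)benzoate
Product: 6 1-[3,4-bis(benzyloxy)phenyl]-3-(2-hydroxy-3,4,5-trimethoxyphenyl)propane-1,3-dione
Conditions: NaH (4 equiv), THF, reflux; then cold 1 M HCl
Reagents that add atoms: none
Why: Crossed Claisen condensation: the phenoxide/enolate dianion of 4 is C-acylated by the non-enolisable ester and the equilibrium is pulled over by the stabilised β-diketonate, while benzyl and methyl ethers are inert to NaH.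

**Step 3**
Reactants: 6 1-[3,4-bis(benzyloxy)phenyl]-3-(2-hydroxy-3,4,5-trimethoxyphenyl)propane-1,3-dione
Product: 9 2-[3,4-bis(benzyloxy)phenyl]-5-hydroxy-6,7,8-trimethoxy-4H-chromen-4-one, via quinone monoketal 7 (not isolated), via dihydrochromenone ketal 8 (not isolated)
Conditions: PhI(OAc)2 (1.05 equiv), MeOH/CH2Cl2 1:4 (0.02 M), −20 → 0 °C; then CSA (10 mol%), rt
Reagents that add atoms: methanol, CO (adds the second methoxy at the ketal carbon of 7; one of the two equivalent ketal methoxy groups leaves again on aromatisation)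
Why: Proposed new method: PhI(OAc)2/MeOH dearomatises the p-methoxyphenol of 6 to the 4,4-dimethoxy quinone monoketal 7, whose C5=C6 bond carries the only ring hydrogen and is a doubly activated Michael acceptor (ring C=O and side-chain C=O); the chelated Z-enol oxygen of the β-diketone closes 6-endo onto that carbon (oxa-Michael or oxa-6π) to give 8, and acid-induced loss of one ketal methanol rearomatises to 9, so the net result is an intramolecular dehydrogenative C(aryl)–H/O–H coupling that forms O1–C8a and keeps the 5-OH and all three OMe groups; the closest known reactions are PhI(OAc)2 oxidation of p-methoxyphenols to quinone monoketals and Michael addition–aromatisation of nucleophiles to such ketals (Hauser–Kraus-type annulations).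

**Step 4**
Reactants: 9 2-[3,4-bis(benzyloxy)phenyl]-5-hydroxy-6,7,8-trimethoxy-4H-chromen-4-one
Product: 11 2-[3,4-bis(benzyloxy)phenyl]-3,5-dihydroxy-6,7,8-trimethoxy-4H-chromen-4-one, via flavone epoxide 10 (not isolated)
Conditions: DMDO (3 equiv, in acetone), CH2Cl2, 0 °C → rt; then TsOH (cat.), CH2Cl2, rt
Reagents that add atoms: dimethyldioxirane (DMDO), CC1(C)OO1
Why: Dioxirane epoxidation of the enol-ether-like C2=C3 bond, then acid-catalysed opening at C2 (cation stabilised by O1 and the aryl group) and loss of H-3 gives the 3-hydroxyflavone; the chelated 5-OH, the OMe groups and the benzyl ethers should tolerate DMDO at 0 °C.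

**Step 5**
Reactants: 11 2-[3,4-bis(benzyloxy)phenyl]-3,5-dihydroxy-6,7,8-trimethoxy-4H-chromen-4-one
Product: 12 3,5,3',4'-tetrahydroxy-6,7,8-trimethoxyflavone
Conditions: H2 (1 atm), 10% Pd/C, THF/MeOH, rt
Reagents that add atoms: none
Why: Catalytic hydrogenolysis cleaves only the two aryl benzyl ethers; the aryl methyl ethers and the chelated pyranone C2=C3 and C=O are not reduced at 1 atm.

**Compound list**
1 | 2,3,4-trimethoxyphenol | COc1ccc(O)c(OC)c1OC | starting material
2 | acetic acid | CC(=O)O | starting material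
3 | 2,3,4-trimethoxyphenyl acetate (not isolated) | COc1ccc(OC(C)=O)c(OC)c1OC | intermediate
4 | 1-(2-hydroxy-3,4,5-trimethoxyphenyl)ethanone | CC(=O)c1cc(OC)c(OC)c(OC)c1O | intermediate
5 | methyl 3,4-bis(benzyloxy)benzoate | COC(=O)c1ccc(OCc2ccccc2)c(OCc2ccccc2)c1 | starting material
6 | 1-[3,4-bis(benzyloxy)phenyl]-3-(2-hydroxy-3,4,5-trimethoxyphenyl)propane-1,3-dione (mainly enol form) | O=C(CC(=O)c1ccc(OCc2ccccc2)c(OCc2ccccc2)c1)c1cc(OC)c(OC)c(OC)c1O | intermediate
7 | 6-{3-[3,4-bis(benzyloxy)phenyl]-3-oxopropanoyl}-2,3,4,4-tetramethoxycyclohexa-2,5-dien-1-one (not isolated) | COC1=C(OC)C(OC)(OC)C=C(C(=O)CC(=O)c2ccc(OCc3ccccc3)c(OCc3ccccc3)c2)C1=O | intermediate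
8 | 2-[3,4-bis(benzyloxy)phenyl]-5-hydroxy-6,7,8,8-tetramethoxy-8,8a-dihydro-4H-chromen-4-one (racemic at C8a, not isolated) | OC1=C2C(=O)C=C(c3ccc(OCc4ccccc4)c(OCc4ccccc4)c3)OC2C(OC)(OC)C(OC)=C1OC | intermediate
9 | 2-[3,4-bis(benzyloxy)phenyl]-5-hydroxy-6,7,8-trimethoxy-4H-chromen-4-one | COc1c(OC)c(O)c2c(=O)cc(-c3ccc(OCc4ccccc4)c(OCc4ccccc4)c3)oc2c1OC | intermediate
10 | 2-[3,4-bis(benzyloxy)phenyl]-2,3-epoxy-5-hydroxy-6,7,8-trimethoxy-2,3-dihydro-4H-chromen-4-one (racemic, cis-fused epoxide, not isolated) | COc1c(OC)c(O)c2C(=O)C3OC3(c4ccc(OCc5ccccc5)c(OCc5ccccc5)c4)Oc2c1OC | intermediate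
11 | 2-[3,4-bis(benzyloxy)phenyl]-3,5-dihydroxy-6,7,8-trimethoxy-4H-chromen-4-one | COc1c(OC)c(O)c2c(=O)c(O)c(-c3ccc(OCc4ccccc4)c(OCc4ccccc4)c3)oc2c1OC | intermediate
12 | 3,5,3',4'-tetrahydroxy-6,7,8-trimethoxyflavone (achiral) | COc1c(OC)c(O)c2c(=O)c(O)c(-c3ccc(O)c(O)c3)oc2c1OC | target

**Step count**
Total steps: 5. Longest linear sequence: 5 (1 → 4 → 6 → 9 → 11 → 12).

**Three steps most likely to fail**

(i) Step 3, the proposed new oxidative C–O closure. The risks are α-oxidation of the diketone by the iodane, conjugate addition of methanol instead of the enol oxygen, and over-oxidation of 9, which is itself a p-methoxyphenol. The fallback uses known chemistry, sets out from 4 and comes back at 9. NBS in MeCN at 0 °C brominates the single free ring position of 4 to give 1-(2-bromo-6-hydroxy-3,4,5-trimethoxyphenyl)ethanone F1. Crossed Claisen condensation of F1 with 5 (NaH, THF, reflux) gives 1-[3,4-bis(benzyloxy)phenyl]-3-(2-bromo-6-hydroxy-3,4,5-trimethoxyphenyl)propane-1,3-dione F2. CuI (10 mol%) and K2CO3 in DMF at 100 °C then close the pyranone by intramolecular Ullmann-type O-arylation of the diketonate at the C–Br bond, which gives 9.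

(ii) Step 4, the dioxirane C3-oxygenation. The risks are slow epoxidation of the electron-poor C2=C3 bond and oxidation of the electron-rich free-phenol A ring or of benzylic C–H. The fallback sets out from 9 and comes back at 12. BnBr and K2CO3 in DMF at 70 °C give 5-(benzyloxy)-2-[3,4-bis(benzyloxy)phenyl]-6,7,8-trimethoxy-4H-chromen-4-one F3. LDA in THF at −78 °C lithiates C3, and B(OMe)3 traps the anion as dimethyl {5-(benzyloxy)-2-[3,4-bis(benzyloxy)phenyl]-6,7,8-trimethoxy-4-oxo-4H-chromen-3-yl}boronate F4, which is not isolated. H2O2/AcOH oxidises it to 5-(benzyloxy)-2-[3,4-bis(benzyloxy)phenyl]-3-hydroxy-6,7,8-trimethoxy-4H-chromen-4-one F5. H2 over Pd/C removes all three benzyl groups and gives 12.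

(iii) Step 2, the crossed Claisen condensation. The risks are sluggish acylation by the electron-rich ester and acid-induced cyclodehydration of 6 on work-up, which would give the 5-unsubstituted flavone. The fallback is the Baker–Venkataraman route, sets out from 4 and comes back at 6. O-Aroylation of 4 with commercial 3,4-bis(benzyloxy)benzoyl chloride F6 in pyridine gives 2-acetyl-4,5,6-trimethoxyphenyl 3,4-bis(benzyloxy)benzoate F7. KOH in pyridine at 50 °C then effects the intramolecular O→C acyl shift to 6.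

**Further compounds**
F1 | step 3 | 1-(2-bromo-6-hydroxy-3,4,5-trimethoxyphenyl)ethanone | CC(=O)c1c(Br)c(OC)c(OC)c(OC)c1O
F2 | step 3 | 1-[3,4-bis(benzyloxy)phenyl]-3-(2-bromo-6-hydroxy-3,4,5-trimethoxyphenyl)propane-1,3-dione | O=C(CC(=O)c1ccc(OCc2ccccc2)c(OCc2ccccc2)c1)c1c(Br)c(OC)c(OC)c(OC)c1O
F3 | step 4 | 5-(benzyloxy)-2-[3,4-bis(benzyloxy)phenyl]-6,7,8-trimethoxy-4H-chromen-4-one | COc1c(OC)c(OCc2ccccc2)c2c(=O)cc(-c3ccc(OCc4ccccc4)c(OCc4ccccc4)c3)oc2c1OC
F4 | step 4 | dimethyl {5-(benzyloxy)-2-[3,4-bis(benzyloxy)phenyl]-6,7,8-trimethoxy-4-oxo-4H-chromen-3-yl}boronate | COB(OC)c1c(-c2ccc(OCc3ccccc3)c(OCc3ccccc3)c2)oc2c(OC)c(OC)c(OC)c(OCc3ccccc3)c2c1=O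
F5 | step 4 | 5-(benzyloxy)-2-[3,4-bis(benzyloxy)phenyl]-3-hydroxy-6,7,8-trimethoxy-4H-chromen-4-one | COc1c(OC)c(OCc2ccccc2)c2c(=O)c(O)c(-c3ccc(OCc4ccccc4)c(OCc4ccccc4)c3)oc2c1OC
F6 | step 2 | 3,4-bis(benzyloxy)benzoyl chloride | O=C(Cl)c1ccc(OCc2ccccc2)c(OCc2ccccc2)c1
F7 | step 2 | 2-acetyl-4,5,6-trimethoxyphenyl 3,4-bis(benzyloxy)benzoate | CC(=O)c1cc(OC)c(OC)c(OC)c1OC(=O)c1ccc(OCc2ccccc2)c(OCc2ccccc2)c1
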